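**Strategy.** The γ-lactone ring (O1, C2, C3, C4, C5) with its aroyl ketone on C3 is treated as the hydrolytic isomer of a 2-aryl-4,5-dihydrofuran-3-carboxylate. The ketone carbon on C3 and the O1-bearing C5 are 1,4-related across C3–C4, so the ketone oxygen and O1 can be merged into one cyclic enol ether. One palladium-catalysed oxidative cyclisation–methoxycarbonylation of a homopropargylic alcohol forms the temporary O1–C(aryl) bond (5-endo-dig) and the permanent C3–C2 bond. The precursor is an (R)-configured 4-aryl-2-(3,4-dimethoxybenzyl)but-3-yn-1-ol with the phenol masked as benzyl ether. Its only stereocentre, the future C4, comes from an organocatalytic α-hydroxymethylation. Aqueous acid then switches the dihydrofuran into the lactone, C3 settling trans.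

Key step: step 7

Assumption: C3 of the target, flanked by the ketone and the lactone carbonyl, is configurationally labile; the trans (3S,4R) arrangement of the target is taken to be the thermodynamic one and is set by equilibration.

Step 1
Reactants: 1 3-(3,4-dimethoxyphenyl)propan-1-ol
Product: 2 3-(3,4-dimethoxyphenyl)propanal
Conditions: TEMPO (10 mol%), PhI(OAc)2 (1.1 equiv), CH2Cl2, rt
Reagents that add atoms: none
Why: TEMPO/PhI(OAc)2 oxidation (oxoammonium-mediated alcohol oxidation) should stop at the aldehyde without touching the electron-rich veratryl ring.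

Step 2
Reactants: 2 3-(3,4-dimethoxyphenyl)propanal; 3 formaldehyde
Product: 4 (2S)-2-[(3,4-dimethoxyphenyl)methyl]-3-hydroxypropanal
Conditions: 37% aq. CH2O (3 equiv), (R)-2-[diphenyl(trimethylsilyloxy)methyl]pyrrolidine (20 mol%), pH 7 phosphate buffer, toluene, rt
Reagents that add atoms: formaldehyde (compound 3), C=O
Why: Organocatalytic α-hydroxymethylation (enamine-mediated aldol addition to formaldehyde): the (E)-enamine formed from 2 and the (R)-configured catalyst is shielded on one face by the diphenyl(silyloxy)methyl group, so formaldehyde should add to the open face and create the (S)-configured centre that becomes C4 of the target, the buffered two-phase medium holding back enolisation of the product.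

Step 3
Reactants: 4 (2S)-2-[(3,4-dimethoxyphenyl)methyl]-3-hydroxypropanal
Product: 5 (2S)-3-[(tert-butyldimethylsilyl)oxy]-2-[(3,4-dimethoxyphenyl)methyl]propanal
Conditions: TBSCl, imidazole, CH2Cl2, 0 °C to rt (crude 4 used at once)
Reagents that add atoms: tert-butyldimethylsilyl chloride, CC(C)(C)[Si](C)(C)Cl
Why: Standard imidazole-promoted silylation of the primary hydroxyl, carried out on the crude hydroxy aldehyde, should break up its hemiacetal oligomers and shut off dehydration and retro-aldol loss of formaldehyde before the centre can racemise.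

Step 4
Reactants: 5 (2S)-3-[(tert-butyldimethylsilyl)oxy]-2-[(3,4-dimethoxyphenyl)methyl]propanal
Product: 6 tert-butyl{[(2R)-2-[(3,4-dimethoxyphenyl)methyl]but-3-yn-1-yl]oxy}dimethylsilane
Conditions: dimethyl (1-diazo-2-oxopropyl)phosphonate, K2CO3, MeOH, 0 °C to rt
Reagents that add atoms: dimethyl (1-diazo-2-oxopropyl)phosphonate, CC(=O)C(=[N+]=[N-])P(=O)(OC)OC
Why: Ohira–Bestmann variant of the Seyferth–Gilbert homologation: the diazophosphonate anion released by methanolysis adds to the aldehyde faster than the mild carbonate base enolises it at 0 °C, so the centre should be retained (it becomes R only through the change in CIP priorities) and the silyl ether is untouched.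

Step 5
Reactants: 7 4-iodo-2-methoxyphenol
Product: 8 1-(benzyloxy)-4-iodo-2-methoxybenzene
Conditions: BnBr, K2CO3, acetone, reflux
Reagents that add atoms: benzyl bromide, BrCc1ccccc1
Why: Williamson etherification of the phenoxide with benzyl bromide masks the phenol, which would otherwise be exposed to the oxidant of the carbonylation.

Step 6
Reactants: 6 tert-butyl{[(2R)-2-[(3,4-dimethoxyphenyl)methyl]but-3-yn-1-yl]oxy}dimethylsilane; 8 1-(benzyloxy)-4-iodo-2-methoxybenzene
Product: 10 (2R)-4-[4-(benzyloxy)-3-methoxyphenyl]-2-[(3,4-dimethoxyphenyl)methyl]but-3-yn-1-ol, via silyl ether 9 (not isolated)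
Conditions: Pd(PPh3)2Cl2 (2 mol%), CuI (4 mol%), Et3N/THF, degassed, rt to 40 °C; then TBAF (1.5 equiv), rt
Reagents that add atoms: none
Why: Sonogashira coupling of the terminal alkyne with the aryl iodide should proceed near room temperature without touching the propargylic centre, and fluoride added to the same flask cleaves the primary silyl ether to free the hydroxyl needed as nucleophile.

Step 7
Reactants: 10 (2R)-4-[4-(benzyloxy)-3-methoxyphenyl]-2-[(3,4-dimethoxyphenyl)methyl]but-3-yn-1-ol; 11 carbon monoxide; 12 methanol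
Product: 13 methyl (4R)-2-[4-(benzyloxy)-3-methoxyphenyl]-4-[(3,4-dimethoxyphenyl)methyl]-4,5-dihydrofuran-3-carboxylate
Conditions: PdCl2(MeCN)2 (5 mol%), p-benzoquinone (1.5 equiv), CO (1 atm), MeOH, 0 °C to rt
Reagents that add atoms: carbon monoxide (compound 11), [C-]#[O+]; methanol (compound 12), CO
Why: Divalent palladium coordinates the alkyne of 10 and the primary hydroxyl adds anti to it at the aryl-bearing alkyne carbon, so the temporary 4,5-dihydrofuran ring closes in the 5-endo-dig mode and palladium ends on the carbon that becomes C3 of the lactone. CO insertion into this vinyl–palladium bond and methanolysis of the acylpalladium form the C3–C2 bond as a methyl ester, and p-benzoquinone returns zerovalent palladium to the divalent state. The closest known reaction type is the oxidative heterocyclisation–alkoxycarbonylation of alkynols, 2-alkynylphenols and 2-alkynylanilines under divalent palladium, CO and an alcohol. No stereocentre is created: C4 of 13 is the propargylic centre of 10, which is not acidic under these cold, overall neutral conditions. The step needs oxygen attack at the aryl-bearing carbon (5-endo, not 4-exo) and CO capture ahead of protonolysis of the vinylpalladium or of an alkoxycarbonylpalladium pathway to an arylidene lactone. The para-benzyloxy group makes the aryl-bearing alkyne carbon the electrophilic one and the four-membered alternative is strained, while base-free chloride conditions, a CO atmosphere and methanol as solvent favour alkyne activation and fast trapping of the acyl species.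

Step 8
Reactants: 13 methyl (4R)-2-[4-(benzyloxy)-3-methoxyphenyl]-4-[(3,4-dimethoxyphenyl)methyl]-4,5-dihydrofuran-3-carboxylate
Product: 15 (3S,4R)-3-[4-(benzyloxy)-3-methoxybenzoyl]-4-[(3,4-dimethoxyphenyl)methyl]oxolan-2-one, via hydroxy keto ester 14 (not isolated)
Conditions: 1 M aq. HCl/THF (1:2), 45 °C
Reagents that add atoms: water, O
Why: Acid-catalysed enol ether hydrolysis followed by lactonisation (the reverse of the acyl-lactone rearrangement): protonation at C3 gives an oxocarbenium ion stabilised by the ring oxygen and the para-alkoxyaryl ring, water opens it to hydroxy keto ester 14, whose primary hydroxyl closes the five-membered lactone on the methyl ester (5-exo-trig) with loss of methanol, and C3, lying between two carbonyls, should equilibrate through the enol to the trans (3S) epimer while the non-enolisable C4 stays R.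

Step 9
Reactants: 15 (3S,4R)-3-[4-(benzyloxy)-3-methoxybenzoyl]-4-[(3,4-dimethoxyphenyl)methyl]oxolan-2-one
Product: 16 (3S,4R)-4-[(3,4-dimethoxyphenyl)methyl]-3-(4-hydroxy-3-methoxybenzoyl)oxolan-2-one
Conditions: H2 (1 atm), 10% Pd/C, EtOAc, rt
Reagents that add atoms: none
Why: Hydrogenolysis of the benzyl aryl ether over Pd/C under one atmosphere of hydrogen should be much faster than reduction of the electron-rich aryl ketone or the lactone, and the neutral medium leaves the trans relationship at C3/C4 as set.

**Compound list**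

1 | 3-(3,4-dimethoxyphenyl)propan-1-ol | COc1ccc(CCCO)cc1OC | starting material
2 | 3-(3,4-dimethoxyphenyl)propanal | COc1ccc(CCC=O)cc1OC | intermediate
3 | formaldehyde | C=O | starting material
4 | (2S)-2-[(3,4-dimethoxyphenyl)methyl]-3-hydroxypropanal | OC[C@@H](C=O)Cc1ccc(OC)c(OC)c1 | intermediate
5 | (2S)-3-[(tert-butyldimethylsilyl)oxy]-2-[(3,4-dimethoxyphenyl)methyl]propanal | CC(C)(C)[Si](C)(C)OC[C@@H](C=O)Cc1ccc(OC)c(OC)c1 | intermediate
6 | tert-butyl{[(2R)-2-[(3,4-dimethoxyphenyl)methyl]but-3-yn-1-yl]oxy}dimethylsilane | CC(C)(C)[Si](C)(C)OC[C@@H](C#C)Cc1ccc(OC)c(OC)c1 | intermediate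
7 | 4-iodo-2-methoxyphenol | COc1cc(I)ccc1O | starting material
8 | 1-(benzyloxy)-4-iodo-2-methoxybenzene | COc1cc(I)ccc1OCc1ccccc1 | intermediate
9 | tert-butyl{[(2R)-4-[4-(benzyloxy)-3-methoxyphenyl]-2-[(3,4-dimethoxyphenyl)methyl]but-3-yn-1-yl]oxy}dimethylsilane | CC(C)(C)[Si](C)(C)OC[C@@H](C#Cc1ccc(OCc2ccccc2)c(OC)c1)Cc1ccc(OC)c(OC)c1 | intermediate
10 | (2R)-4-[4-(benzyloxy)-3-methoxyphenyl]-2-[(3,4-dimethoxyphenyl)methyl]but-3-yn-1-ol | OC[C@@H](C#Cc1ccc(OCc2ccccc2)c(OC)c1)Cc1ccc(OC)c(OC)c1 | intermediate
11 | carbon monoxide | [C-]#[O+] | starting material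
12 | methanol | CO | starting material
13 | methyl (4R)-2-[4-(benzyloxy)-3-methoxyphenyl]-4-[(3,4-dimethoxyphenyl)methyl]-4,5-dihydrofuran-3-carboxylate | COC(=O)C1=C(c2ccc(OCc3ccccc3)c(OC)c2)OC[C@@H]1Cc1ccc(OC)c(OC)c1 | intermediate
14 | methyl (3R)-2-[4-(benzyloxy)-3-methoxybenzoyl]-3-[(3,4-dimethoxyphenyl)methyl]-4-hydroxybutanoate (C2 epimers) | OC[C@@H](C(C(=O)OC)C(=O)c1ccc(OCc2ccccc2)c(OC)c1)Cc1ccc(OC)c(OC)c1 | intermediate
15 | (3S,4R)-3-[4-(benzyloxy)-3-methoxybenzoyl]-4-[(3,4-dimethoxyphenyl)methyl]oxolan-2-one | COc1cc(C(=O)[C@H]2C(=O)OC[C@@H]2Cc2ccc(OC)c(OC)c2)ccc1OCc1ccccc1 | intermediate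
16 | (3S,4R)-4-[(3,4-dimethoxyphenyl)methyl]-3-(4-hydroxy-3-methoxybenzoyl)oxolan-2-one | COc1cc(C(=O)[C@H]2C(=O)OC[C@@H]2Cc2ccc(OC)c(OC)c2)ccc1O | target

**Step count.** Total: 9 steps. Longest linear sequence: 8 steps (steps 1, 2, 3, 4, 6, 7, 8, 9); step 5 is a one-step side branch.

**Steps most likely to fail**

Step 7. The vinylpalladium intermediate may be protonated before it captures CO, leaving plain cycloisomerisation. Carbonylation may also begin at the hydroxyl and close the ring in the other sense. The fallback separates the two bond formations. It sets out from 10, which would be treated with I2 and NaHCO3 in MeCN at 0 °C. This 5-endo-dig iodocyclisation should give (3S)-5-[4-(benzyloxy)-3-methoxyphenyl]-3-[(3,4-dimethoxyphenyl)methyl]-4-iodo-2,3-dihydrofuran F1. The vinyl iodide would then be methoxycarbonylated under zerovalent palladium (Pd(PPh3)4, Et3N, CO 1 atm, MeOH/DMF, 60 °C). This comes back to the route at 13.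

Step 8. Hydrolysis of the push–pull enol ether may stall. Under more forcing acid it may run on into lactone opening and decarboxylation. The fallback accepts the decarboxylation and rebuilds the lactone by a Claisen-type ring closure. It sets out from 13. Saponification (LiOH, THF/MeOH/H2O, 60 °C), then acidification and warming (1 M HCl, 50 °C), should give (3R)-1-[4-(benzyloxy)-3-methoxyphenyl]-3-[(3,4-dimethoxyphenyl)methyl]-4-hydroxybutan-1-one F2. Acylation of the primary hydroxyl (ClCO2Me, pyridine, CH2Cl2, 0 °C) would give (2R)-4-[4-(benzyloxy)-3-methoxyphenyl]-2-[(3,4-dimethoxyphenyl)methyl]-4-oxobutyl methyl carbonate F3. With LiHMDS (2.2 equiv, THF, −78 to 0 °C) the ketone enolate should attack the carbonate carbonyl in a 5-exo-trig closure and expel methoxide. After acidic work-up this comes back to the route at 15.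

Step 2. Enantiopurity may erode through enolisation, dehydration or retro-aldol cleavage of the unprotected β-hydroxy aldehyde, and the material may oligomerise before silylation. The fallback sets the centre with a chiral auxiliary. It sets out from 1 and comes back to the route at 5.
- Oxidation of 1 (TEMPO cat., NaOCl cat., NaClO2, MeCN/phosphate buffer) would give 3-(3,4-dimethoxyphenyl)propanoic acid F4.
- Acylation of (4R)-4-benzyl-1,3-oxazolidin-2-one via the mixed pivalic anhydride (PivCl, Et3N, LiCl, THF) would give (4R)-4-benzyl-3-[3-(3,4-dimethoxyphenyl)propanoyl]-1,3-oxazolidin-2-one F5.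
- The chelated titanium enolate (TiCl4, i-Pr2NEt, CH2Cl2, 0 °C) would be hydroxymethylated with s-trioxane/TiCl4 on the face away from the auxiliary benzyl group. This should give (4R)-4-benzyl-3-{(2S)-2-[(3,4-dimethoxyphenyl)methyl]-3-hydroxypropanoyl}-1,3-oxazolidin-2-one F6.
- Silylation (TBSCl, imidazole) would give (4R)-4-benzyl-3-{(2S)-3-[(tert-butyldimethylsilyl)oxy]-2-[(3,4-dimethoxyphenyl)methyl]propanoyl}-1,3-oxazolidin-2-one F7.
- Reductive removal of the auxiliary (LiBH4, THF/MeOH, 0 °C) would give (2R)-3-[(tert-butyldimethylsilyl)oxy]-2-[(3,4-dimethoxyphenyl)methyl]propan-1-ol F8.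
- Dess–Martin oxidation (NaHCO3, CH2Cl2) would then give 5.

**Further compounds**

F1 | step 7 | (3S)-5-[4-(benzyloxy)-3-methoxyphenyl]-3-[(3,4-dimethoxyphenyl)methyl]-4-iodo-2,3-dihydrofuran | IC1=C(c2ccc(OCc3ccccc3)c(OC)c2)OC[C@@H]1Cc1ccc(OC)c(OC)c1
F2 | step 8 | (3R)-1-[4-(benzyloxy)-3-methoxyphenyl]-3-[(3,4-dimethoxyphenyl)methyl]-4-hydroxybutan-1-one | OC[C@@H](CC(=O)c1ccc(OCc2ccccc2)c(OC)c1)Cc1ccc(OC)c(OC)c1
F3 | step 8 | (2R)-4-[4-(benzyloxy)-3-methoxyphenyl]-2-[(3,4-dimethoxyphenyl)methyl]-4-oxobutyl methyl carbonate | COC(=O)OC[C@@H](CC(=O)c1ccc(OCc2ccccc2)c(OC)c1)Cc1ccc(OC)c(OC)c1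
F4 | step 2 | 3-(3,4-dimethoxyphenyl)propanoic acid | COc1ccc(CCC(=O)O)cc1OC
F5 | step 2 | (4R)-4-benzyl-3-[3-(3,4-dimethoxyphenyl)propanoyl]-1,3-oxazolidin-2-one | COc1ccc(CCC(=O)N2[C@H](Cc3ccccc3)COC2=O)cc1OC
F6 | step 2 | (4R)-4-benzyl-3-{(2S)-2-[(3,4-dimethoxyphenyl)methyl]-3-hydroxypropanoyl}-1,3-oxazolidin-2-one | OC[C@@H](C(=O)N1[C@H](Cc2ccccc2)COC1=O)Cc1ccc(OC)c(OC)c1
F7 | step 2 | (4R)-4-benzyl-3-{(2S)-3-[(tert-butyldimethylsilyl)oxy]-2-[(3,4-dimethoxyphenyl)methyl]propanoyl}-1,3-oxazolidin-2-one | CC(C)(C)[Si](C)(C)OC[C@@H](C(=O)N1[C@H](Cc2ccccc2)COC1=O)Cc1ccc(OC)c(OC)c1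
F8 | step 2 | (2R)-3-[(tert-butyldimethylsilyl)oxy]-2-[(3,4-dimethoxyphenyl)methyl]propan-1-ol | CC(C)(C)[Si](C)(C)OC[C@@H](CO)Cc1ccc(OC)c(OC)c1
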